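**Retrosynthetic overview**

1. The side chain is numbered from the ether CH2 (C1'). The strategy rests on the E-trisubstituted C2'=C3' alkene, which carries the C3' methyl and the C1' oxymethylene on neighbouring carbons beside the (R)-carbinol C4'. This is the pattern left by syn methylmetalation of a terminal propargylic alkyne followed by capture with a one-carbon electrophile.
2. Late disconnections: O–O unmasking of a monoperoxyketal; C5'=C6' by cross-metathesis with protected 2-methylbut-3-en-2-yl hydroperoxide; C1'–O by Mitsunobu etherification with 4-hydroxy-5-methylcoumarin.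
3. Key disconnection: allylic alcohol 12 from (R)-silyloxy enyne 7 by zirconium-catalysed methylalumination (C3'–CH3) and formaldehyde trapping (C1'–C2'). Enyne 7 comes from acrolein and ethynyltrimethylsilane through a lipase resolution.
4. Rings: only the pyranone ring of the coumarin is built (step 6, from the o-hydroxyacetophenone); the benzene ring is bought and the side chain stays acyclic.

Key step: step 5

Assumption: the lipase follows the usual substituent-size rule, with the silylethynyl arm as the large and the vinyl group as the medium substituent, so the (R)-alcohol is the enantiomer that is acylated.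

**Route**

Step 1
Reactants: 1 ethynyltrimethylsilane; 2 acrolein
Product: 4 rac-5-(trimethylsilyl)pent-1-en-4-yn-3-ol, via lithium (trimethylsilyl)acetylide 3 (not isolated)
Conditions: n-BuLi, THF, −78 °C; then 2, −78 °C; H2O
Reagents that add atoms: none
Why: Deprotonation gives the lithium acetylide, which should add 1,2 to the aldehyde of acrolein at low temperature (acetylide addition to an enal); the carbinol is formed racemic.

Step 2
Reactants: 4 rac-5-(trimethylsilyl)pent-1-en-4-yn-3-ol
Product: 5 (R)-5-(trimethylsilyl)pent-1-en-4-yn-3-yl acetate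
Conditions: immobilised Candida antarctica lipase B (Novozym 435), vinyl acetate (3 equiv), hexane, 30 °C, stopped at about 40% conversion; chromatography
Reagents that add atoms: vinyl acetate, C=COC(C)=O
Why: Lipase-catalysed kinetic resolution by irreversible transesterification: by the empirical size rule for lipase acylation of secondary alcohols the (R)-alcohol should react faster, so stopping below half conversion should give the (R)-acetate in high enantiomeric purity and leave the (S)-alcohol, which is separated.

Step 3
Reactants: 5 (R)-5-(trimethylsilyl)pent-1-en-4-yn-3-yl acetate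
Product: 6 (R)-pent-1-en-4-yn-3-ol
Conditions: K2CO3 (0.2 equiv), MeOH, 0 °C → rt; Et2O extraction, concentrated cold (volatile)
Reagents that add atoms: none
Why: Base-catalysed methanolysis should cleave the acetate at the acyl carbon and protodesilylate the alkynylsilane in the same operation, leaving the C–O bond of the stereocentre untouched.

Step 4
Reactants: 6 (R)-pent-1-en-4-yn-3-ol
Product: 7 (R)-3-(tert-butyldimethylsilyloxy)pent-1-en-4-yne
Conditions: TBSCl, imidazole, CH2Cl2, 0 °C → rt
Reagents that add atoms: tert-butyldimethylsilyl chloride (TBSCl), CC(C)(C)[Si](C)(C)Cl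
Why: Imidazole-promoted silylation of a secondary alcohol masks the hydroxyl toward AlMe3 and lowers the volatility of the enyne.

Step 5
Reactants: 7 (R)-3-(tert-butyldimethylsilyloxy)pent-1-en-4-yne; 8 trimethylaluminium; 9 formaldehyde (charged as paraformaldehyde)
Product: 12 (R,E)-4-(tert-butyldimethylsilyloxy)-3-methylhexa-2,5-dien-1-ol, via alkenyldimethylalane 10 (not isolated), via lithium alkenylalanate 11 (not isolated)
Conditions: 8 (3 equiv), Cp2ZrCl2 (0.3 equiv), CH2Cl2, 0 °C → rt; volatiles removed in vacuo, hexane; n-BuLi, −78 → 0 °C; 9 as (CH2O)n, THF, 0 °C → rt; aq. potassium sodium tartrate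
Reagents that add atoms: none
Why: Cp2ZrCl2 and AlMe3 form a methylzirconocene–aluminate species that adds Me–Zr across the terminal alkyne of 7 in a concerted syn four-centre fashion, methyl to the internal carbon (C3') and metal to the terminal carbon, and Zr-to-Al exchange then gives the (E)-alkenylalane 10 and returns zirconium to the cycle. n-BuLi converts 10 into the more nucleophilic alanate 11, whose alkenyl group is transferred to formaldehyde with retention of geometry, forming the C1'–C2' bond so that the C3' methyl and the new CH2OH lie on the same side of the alkene, the E geometry required. The closest known reaction type is the zirconium-catalysed methylalumination of terminal alkynes (Negishi carboalumination) with ate-complex trapping by formaldehyde, the standard entry to (E)-3-methylalk-2-en-1-ols. No ring is closed and no stereocentre is created; the (R)-centre at C4' is carried through because no bond to it is made or broken. The step needs methyl delivery to the internal carbon, syn addition and reaction at the alkyne instead of the vinyl group: the first follows from the preference of the metal for the less hindered terminal carbon, the second from the concerted mechanism, and the third from the much lower reactivity of an unactivated monosubstituted alkene toward the achiral zirconocene. The bulky silyl ether should keep the propargylic oxygen from binding aluminium, and the low temperature should limit Lewis-acid ionisation of the allylic–propargylic C–O bond.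

Step 6
Reactants: 13 1-(2-hydroxy-6-methylphenyl)ethanone
Product: 14 4-hydroxy-5-methylcoumarin
Conditions: NaH (3 equiv), diethyl carbonate, toluene, 110 °C; aq. HCl
Reagents that add atoms: diethyl carbonate, CCOC(=O)OCC
Why: Base-mediated condensation of the o-hydroxyacetophenone with diethyl carbonate (Claisen-type acylation of the ketone enolate followed by lactonisation onto the phenoxide) should close the pyranone ring and place the aryl methyl at C5.

Step 7
Reactants: 12 (R,E)-4-(tert-butyldimethylsilyloxy)-3-methylhexa-2,5-dien-1-ol; 14 4-hydroxy-5-methylcoumarin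
Product: 15 4-{[(2E,4R)-4-(tert-butyldimethylsilyloxy)-3-methylhexa-2,5-dien-1-yl]oxy}-5-methyl-2H-chromen-2-one
Conditions: PPh3, DIAD, THF, 0 °C → rt
Reagents that add atoms: none
Why: Mitsunobu etherification: the acidic 4-hydroxycoumarin (a vinylogous carboxylic acid) should be alkylated on O4 by SN2 attack on the primary allylic alkoxyphosphonium ion at C1', leaving the alkene geometry and the C4' stereocentre untouched.

Step 8
Reactants: 15 4-{[(2E,4R)-4-(tert-butyldimethylsilyloxy)-3-methylhexa-2,5-dien-1-yl]oxy}-5-methyl-2H-chromen-2-one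
Product: 16 4-{[(2E,4R)-4-hydroxy-3-methylhexa-2,5-dien-1-yl]oxy}-5-methyl-2H-chromen-2-one
Conditions: HF·pyridine, pyridine, THF, 0 °C → rt
Reagents that add atoms: none
Why: Fluoride cleavage of the silyl ether under pyridine-buffered conditions avoids base attack on the 4-alkoxycoumarin and is too weakly acidic to ionise the doubly allylic carbinol.

Step 9
Reactants: 17 2-methylbut-3-en-2-ol
Product: 18 2-methylbut-3-en-2-yl hydroperoxide
Conditions: 50% aq. H2O2 (5 equiv), cat. H2SO4, 0 °C; extracted into CH2Cl2 and kept in solution
Reagents that add atoms: hydrogen peroxide, OO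
Why: Acid-catalysed perhydrolysis (SN1 substitution of a tertiary allylic alcohol by H2O2): the 1,1-dimethylallyl cation should be captured under kinetic control at its tertiary terminus by the large excess of the alpha-effect nucleophile.

Step 10
Reactants: 18 2-methylbut-3-en-2-yl hydroperoxide
Product: 19 3-[(2-methoxypropan-2-yl)peroxy]-3-methylbut-1-ene
Conditions: 2-methoxypropene, cat. pyridinium p-toluenesulfonate, CH2Cl2, 0 °C; Et3N quench
Reagents that add atoms: 2-methoxypropene, C=C(C)OC
Why: Acid-catalysed addition of the hydroperoxide O–H across the enol ether gives the monoperoxyketal, which removes the ruthenium-incompatible OOH proton and is cleaved later by very mild acid.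

Step 11
Reactants: 16 4-{[(2E,4R)-4-hydroxy-3-methylhexa-2,5-dien-1-yl]oxy}-5-methyl-2H-chromen-2-one; 19 3-[(2-methoxypropan-2-yl)peroxy]-3-methylbut-1-ene
Product: 20 4-{[(2E,4R,5E)-4-hydroxy-7-[(2-methoxypropan-2-yl)peroxy]-3,7-dimethylocta-2,5-dien-1-yl]oxy}-5-methyl-2H-chromen-2-one
Conditions: 19 (4 equiv), second-generation Hoveyda–Grubbs catalyst RuCl2(SIMes)(=CH–C6H4-2-OiPr) (10 mol%), 1,4-benzoquinone (10 mol%), CH2Cl2, 40 °C
Reagents that add atoms: none
Why: Olefin cross-metathesis between the monosubstituted vinyl group of 16 and an excess of the non-dimerising alkene 19: the trisubstituted C2'=C3' alkene and the coumarin C3=C4 bond are too hindered or electron-poor to engage, dialkyl peroxides and peroxyketals are known to tolerate ruthenium carbenes, and the bulky partner should give the E alkene under thermodynamic control.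

Step 12
Reactants: 20 4-{[(2E,4R,5E)-4-hydroxy-7-[(2-methoxypropan-2-yl)peroxy]-3,7-dimethylocta-2,5-dien-1-yl]oxy}-5-methyl-2H-chromen-2-one
Product: 21 4-{[(2E,4R,5E)-7-hydroperoxy-4-hydroxy-3,7-dimethylocta-2,5-dien-1-yl]oxy}-5-methyl-2H-chromen-2-one (CNP0299358.1)
Conditions: AcOH/THF/H2O, rt
Reagents that add atoms: none
Why: Mild acid hydrolysis of the monoperoxyketal (loss of methanol, then hydration of the peroxycarbenium ion) should release the hydroperoxide, the acid being too weak to ionise the doubly allylic alcohol or the allylic coumarinyl ether.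

**Compound list**

1 | ethynyltrimethylsilane | C#C[Si](C)(C)C | starting material
2 | acrolein | C=CC=O | starting material
3 | lithium (trimethylsilyl)acetylide | [Li+].[C-]#C[Si](C)(C)C | intermediate
4 | rac-5-(trimethylsilyl)pent-1-en-4-yn-3-ol | C=CC(O)C#C[Si](C)(C)C | intermediate
5 | (R)-5-(trimethylsilyl)pent-1-en-4-yn-3-yl acetate | CC(=O)O[C@H](C=C)C#C[Si](C)(C)C | intermediate
6 | (R)-pent-1-en-4-yn-3-ol | C#C[C@H](O)C=C | intermediate
7 | (R)-3-(tert-butyldimethylsilyloxy)pent-1-en-4-yne | C#C[C@H](O[Si](C)(C)C(C)(C)C)C=C | intermediate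
8 | trimethylaluminium | C[Al](C)C | starting material
9 | formaldehyde (charged as paraformaldehyde) | C=O | starting material
10 | (R,E)-[3-(tert-butyldimethylsilyloxy)-2-methylpenta-1,4-dien-1-yl]dimethylalane | C/C(=C\[Al](C)C)[C@H](O[Si](C)(C)C(C)(C)C)C=C | intermediate
11 | lithium (R,E)-butyl[3-(tert-butyldimethylsilyloxy)-2-methylpenta-1,4-dien-1-yl]dimethylalanate | [Li+].CCCC[Al-](C)(C)/C=C(\C)[C@H](O[Si](C)(C)C(C)(C)C)C=C | intermediate
12 | (R,E)-4-(tert-butyldimethylsilyloxy)-3-methylhexa-2,5-dien-1-ol | C/C(=C\CO)[C@H](O[Si](C)(C)C(C)(C)C)C=C | intermediate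
13 | 1-(2-hydroxy-6-methylphenyl)ethanone | CC(=O)c1c(C)cccc1O | starting material
14 | 4-hydroxy-5-methylcoumarin (4-hydroxy-5-methyl-2H-chromen-2-one) | Cc1cccc2oc(=O)cc(O)c12 | intermediate
15 | 4-{[(2E,4R)-4-(tert-butyldimethylsilyloxy)-3-methylhexa-2,5-dien-1-yl]oxy}-5-methyl-2H-chromen-2-one | C/C(=C\COc1cc(=O)oc2cccc(C)c12)[C@H](O[Si](C)(C)C(C)(C)C)C=C | intermediate
16 | 4-{[(2E,4R)-4-hydroxy-3-methylhexa-2,5-dien-1-yl]oxy}-5-methyl-2H-chromen-2-one | C/C(=C\COc1cc(=O)oc2cccc(C)c12)[C@H](O)C=C | intermediate
17 | 2-methylbut-3-en-2-ol | C=CC(C)(C)O | starting material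
18 | 2-methylbut-3-en-2-yl hydroperoxide | C=CC(C)(C)OO | intermediate
19 | 3-[(2-methoxypropan-2-yl)peroxy]-3-methylbut-1-ene | C=CC(C)(C)OOC(C)(C)OC | intermediate
20 | 4-{[(2E,4R,5E)-4-hydroxy-7-[(2-methoxypropan-2-yl)peroxy]-3,7-dimethylocta-2,5-dien-1-yl]oxy}-5-methyl-2H-chromen-2-one | C/C(=C\COc1cc(=O)oc2cccc(C)c12)[C@H](O)/C=C/C(C)(C)OOC(C)(C)OC | intermediate
21 | 4-{[(2E,4R,5E)-7-hydroperoxy-4-hydroxy-3,7-dimethylocta-2,5-dien-1-yl]oxy}-5-methyl-2H-chromen-2-one (CNP0299358.1) | C/C(=C\COc1cc(=O)oc2cccc(C)c12)[C@H](O)/C=C/C(C)(C)OO | target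

**Step count**

Total: 12 steps. Longest linear sequence: 9 steps (steps 1, 2, 3, 4, 5, 7, 8, 11, 12). Step 6 and steps 9–10 are side branches.

**Steps most likely to fail**

Step 5 (key step). The methylalumination may be slow or poorly regioselective beside the bulky silyloxy-bearing carbon, AlMe3 may ionise the allylic–propargylic silyl ether, or the alanate may transfer its alkenyl group to formaldehyde incompletely. The fallback sets out from 7 and returns at 12, building the C1'–C2' bond first and introducing the methyl by coupling. Enyne 7 is deprotonated with n-BuLi (THF, −78 °C) and hydroxymethylated with paraformaldehyde to give (R)-4-(tert-butyldimethylsilyloxy)hex-5-en-2-yn-1-ol F1. Hydroxyl-directed anti-hydroalumination with NaAlH2(OCH2CH2OMe)2 (THF, −20 °C, kept cold to avoid elimination of the silyloxy group) places aluminium on C3, and iodinolysis at −78 °C gives (2Z,4R)-4-(tert-butyldimethylsilyloxy)-3-iodohexa-2,5-dien-1-ol F2. Negishi coupling with ZnMe2 and Pd(PPh3)4 in THF replaces iodine by methyl with retention of geometry and gives 12.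

Step 11 (cross-metathesis). The fully substituted allylic carbon of 19 may make the metathesis slow, the peroxide may consume the ruthenium carbene, or a ruthenium hydride may isomerise the free allylic alcohol of 16 to an enone. The fallback sets out from 15 and returns at 21, keeping the peroxide out of the metathesis. Silyl ether 15 is cross-metathesised with an excess of 17 (same second-generation Hoveyda–Grubbs catalyst, CH2Cl2, 40 °C) to give 4-{[(2E,4R,5E)-4-(tert-butyldimethylsilyloxy)-7-hydroxy-3,7-dimethylocta-2,5-dien-1-yl]oxy}-5-methyl-2H-chromen-2-one F3. Acid-catalysed perhydrolysis (50% H2O2, cat. H2SO4, Et2O, 0 °C) then exchanges the tertiary allylic hydroxyl for OOH; the cation should be captured at the tertiary carbon because the other allylic terminus is flanked by the silyloxy-bearing carbon. This gives 4-{[(2E,4R,5E)-4-(tert-butyldimethylsilyloxy)-7-hydroperoxy-3,7-dimethylocta-2,5-dien-1-yl]oxy}-5-methyl-2H-chromen-2-one F4. HF·pyridine (pyridine, THF, 0 °C) removes the silyl group and gives 21.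

Step 2 (lipase resolution). The enzyme may discriminate poorly between the two unsaturated arms, or prefer the other enantiomer, so that the acetate is not obtained enantiopure below half conversion. The fallback sets out from 1 and returns at 6, setting the stereocentre by reagent control. Sonogashira coupling of 1 with (E)-3-iodoprop-2-en-1-ol (Pd(PPh3)2Cl2, CuI, Et3N, THF) gives (E)-5-(trimethylsilyl)pent-2-en-4-yn-1-ol F5. Sharpless asymmetric epoxidation (Ti(OiPr)4, L-(+)-diisopropyl tartrate, t-BuOOH, 4 Å sieves, CH2Cl2, −20 °C) gives [(2S,3S)-3-[(trimethylsilyl)ethynyl]oxiran-2-yl]methanol F6. Iodination (PPh3, I2, imidazole) gives (2R,3S)-2-(iodomethyl)-3-[(trimethylsilyl)ethynyl]oxirane F7. Zinc-mediated reductive opening of the epoxy iodide (Zn, EtOH, reflux) transposes it, with the C3–O bond untouched, to (R)-5-(trimethylsilyl)pent-1-en-4-yn-3-ol F8. K2CO3 in MeOH then removes the C-silyl group and gives 6.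

**Further compounds**

F1 | step 5 | (R)-4-(tert-butyldimethylsilyloxy)hex-5-en-2-yn-1-ol | OCC#C[C@H](O[Si](C)(C)C(C)(C)C)C=C
F2 | step 5 | (2Z,4R)-4-(tert-butyldimethylsilyloxy)-3-iodohexa-2,5-dien-1-ol | OC/C=C(\I)[C@H](O[Si](C)(C)C(C)(C)C)C=C
F3 | step 11 | 4-{[(2E,4R,5E)-4-(tert-butyldimethylsilyloxy)-7-hydroxy-3,7-dimethylocta-2,5-dien-1-yl]oxy}-5-methyl-2H-chromen-2-one | C/C(=C\COc1cc(=O)oc2cccc(C)c12)[C@H](O[Si](C)(C)C(C)(C)C)/C=C/C(C)(C)O
F4 | step 11 | 4-{[(2E,4R,5E)-4-(tert-butyldimethylsilyloxy)-7-hydroperoxy-3,7-dimethylocta-2,5-dien-1-yl]oxy}-5-methyl-2H-chromen-2-one | C/C(=C\COc1cc(=O)oc2cccc(C)c12)[C@H](O[Si](C)(C)C(C)(C)C)/C=C/C(C)(C)OO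
F5 | step 2 | (E)-5-(trimethylsilyl)pent-2-en-4-yn-1-ol | OC/C=C/C#C[Si](C)(C)C
F6 | step 2 | [(2S,3S)-3-[(trimethylsilyl)ethynyl]oxiran-2-yl]methanol | OC[C@@H]1O[C@H]1C#C[Si](C)(C)C
F7 | step 2 | (2R,3S)-2-(iodomethyl)-3-[(trimethylsilyl)ethynyl]oxirane | IC[C@@H]1O[C@H]1C#C[Si](C)(C)C
F8 | step 2 | (R)-5-(trimethylsilyl)pent-1-en-4-yn-3-ol | C[Si](C)(C)C#C[C@H](O)C=C
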